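The route rests on cutting the C2–C3 bond of the central dihydrofuran ring C (O1, C2, C3 and the two carbons shared with aromatic ring B). Opened there, C2 is the doubly activated (benzylic, ether) OCH2 of an aryl benzyl ether that links the aryltetrahydrofuran half to the phenylcoumaran half, and C3 is a diazoacetate carbon on ring B, its ester the latent CH2OH. One catalyst-controlled intramolecular rhodium-carbene C–H insertion closes ring C last, makes C2–C3 and fixes C2; base epimerisation at C3 and reduction finish. The precursor is an ortho-benzyloxy aryldiazoacetate, assembled by Mitsunobu etherification and palladium-catalysed coupling of the aryl iodide with ethyl diazoacetate.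

Key step: step 19

Ring labels: A = guaiacyl ring of the benzyl group; B = aromatic ring fused to ring C; C = central dihydrofuran; D = aromatic ring fused to ring E; E = outer dihydrofuran; F = terminal guaiacyl ring; the saturated oxygen ring is called the THF ring (O1, C2 aryl, C3, C4 benzyl, C5).

Assumption: the sense of induction of the chiral catalysts in steps 15 and 19 is assigned by analogy with simple model substrates; both antipodes of each catalyst, and of that in step 5, are available and the one that gives the drawn configuration is used.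

Step 1
Reactants: 1 vanillin
Product: 2 3-methoxy-4-(triisopropylsilyloxy)benzaldehyde
Conditions: TIPSCl, imidazole, DMF, rt
Reagents that add atoms: triisopropylsilyl chloride, CC(C)[Si](Cl)(C(C)C)C(C)C
Why: Imidazole-mediated O-silylation of the phenol should give a base-robust aryl silyl ether that masks the ring A (and later ring F) phenol until the final fluoride step.

Step 2
Reactants: 2 3-methoxy-4-(triisopropylsilyloxy)benzaldehyde
Product: 3 [3-methoxy-4-(triisopropylsilyloxy)phenyl]methanol
Conditions: NaBH4, MeOH, 0 °C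
Reagents that add atoms: none
Why: Borohydride reduction of the aromatic aldehyde to the benzylic alcohol should leave the aryl silyl ether untouched.

Step 3
Reactants: 3 [3-methoxy-4-(triisopropylsilyloxy)phenyl]methanol
Product: 4 4-(bromomethyl)-2-methoxy-1-(triisopropylsilyloxy)benzene
Conditions: CBr4, PPh3, CH2Cl2, 0 °C, used crude
Reagents that add atoms: carbon tetrabromide, BrC(Br)(Br)Br
Why: The Appel reaction converts the electron-rich benzylic alcohol to the bromide under neutral conditions, which avoids acid that would cleave the silyl ether.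

Step 4
Reactants: 4 4-(bromomethyl)-2-methoxy-1-(triisopropylsilyloxy)benzene, 5 4-bromofuran-2(5H)-one
Product: 7 4-[3-methoxy-4-(triisopropylsilyloxy)benzyl]furan-2(5H)-one, via benzylzinc bromide 6 (not isolated)
Conditions: Zn dust, LiCl, THF, 0 °C; then 5, Pd(PPh3)4 (3 mol%), THF, rt
Reagents that add atoms: none
Why: Zinc insertion gives the benzylic zinc bromide, and Negishi cross-coupling with the vinylogous acyl bromide under zerovalent palladium catalysis should form the sp3–sp2 bond of the beta-benzyl butenolide.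

Step 5
Reactants: 7 4-[3-methoxy-4-(triisopropylsilyloxy)benzyl]furan-2(5H)-one
Product: 8 (R)-4-[3-methoxy-4-(triisopropylsilyloxy)benzyl]dihydrofuran-2(3H)-one
Conditions: H2 (100 atm), Ru(OAc)2(BINAP) (1 mol%, the antipode that leads to the R lactone), MeOH, 50 °C
Reagents that add atoms: none
Why: Asymmetric hydrogenation of the beta-substituted butenolide with the BINAP ruthenium diacetate catalyst should set the lactone C4 (the later C4 of the THF ring) as R by catalyst control of the alkene face.

Step 6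
Reactants: 8 (R)-4-[3-methoxy-4-(triisopropylsilyloxy)benzyl]dihydrofuran-2(3H)-one, 9 4-(allyloxy)-3-methoxybenzaldehyde
Product: 10 (3S,4R)-3-[(4-allyloxy-3-methoxyphenyl)(hydroxy)methyl]-4-[3-methoxy-4-(triisopropylsilyloxy)benzyl]dihydrofuran-2(3H)-one (both carbinol epimers)
Conditions: LiN(SiMe3)2, THF, −78 °C; then 9; AcOH quench
Reagents that add atoms: none
Why: Aldol addition of the lithium lactone enolate takes place anti to the C4 benzyl group and so sets the lactone C3 as S (trans lactone); the carbinol centre is not controlled here and is erased in step 7.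

Step 7
Reactants: 10 (3S,4R)-3-[(4-allyloxy-3-methoxyphenyl)(hydroxy)methyl]-4-[3-methoxy-4-(triisopropylsilyloxy)benzyl]dihydrofuran-2(3H)-one
Product: 11 (3S,4R)-3-(4-allyloxy-3-methoxybenzoyl)-4-[3-methoxy-4-(triisopropylsilyloxy)benzyl]dihydrofuran-2(3H)-one
Conditions: Dess–Martin periodinane, NaHCO3, CH2Cl2, rt
Reagents that add atoms: none
Why: Dess–Martin oxidation converges both carbinol epimers on the beta-keto lactone, whose epimerisable C3 stays in the favoured trans arrangement to the benzyl group.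

Step 8
Reactants: 11 (3S,4R)-3-(4-allyloxy-3-methoxybenzoyl)-4-[3-methoxy-4-(triisopropylsilyloxy)benzyl]dihydrofuran-2(3H)-one
Product: 12 (3S,4R)-3-[(R)-(4-allyloxy-3-methoxyphenyl)(hydroxy)methyl]-4-[3-methoxy-4-(triisopropylsilyloxy)benzyl]dihydrofuran-2(3H)-one
Conditions: RuCl(p-cymene)[(R,R)-TsDPEN] (2 mol%), HCO2H/Et3N (5:2), DMF, 30 °C
Reagents that add atoms: none
Why: Noyori asymmetric transfer hydrogenation should reduce the aryl ketone under catalyst control to the R carbinol (the anti aldol-type isomer, which Felkin–Anh bias also favours), while the acidic C3 remains trans to the benzyl group.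

Step 9
Reactants: 12 (3S,4R)-3-[(R)-(4-allyloxy-3-methoxyphenyl)(hydroxy)methyl]-4-[3-methoxy-4-(triisopropylsilyloxy)benzyl]dihydrofuran-2(3H)-one
Product: 13 (2S,3R)-2-[(R)-(4-allyloxy-3-methoxyphenyl)(hydroxy)methyl]-4-hydroxy-3-[3-methoxy-4-(triisopropylsilyloxy)benzyl]-1-(pyrrolidin-1-yl)butan-1-one
Conditions: pyrrolidine, AlMe3, CH2Cl2, 0 °C to rt
Reagents that add atoms: pyrrolidine, C1CCNC1
Why: Aminolysis of the lactone by the dimethylaluminium amide frees the primary alcohol and turns the carboxyl carbon into a tertiary amide, so the two oxygenated carbons are differentiated without touching the three stereocentres.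

Step 10
Reactants: 13 (2S,3R)-2-[(R)-(4-allyloxy-3-methoxyphenyl)(hydroxy)methyl]-4-hydroxy-3-[3-methoxy-4-(triisopropylsilyloxy)benzyl]-1-(pyrrolidin-1-yl)butan-1-one
Product: 15 [(2R,3S,4R)-2-(4-allyloxy-3-methoxyphenyl)-4-[3-methoxy-4-(triisopropylsilyloxy)benzyl]tetrahydrofuran-3-yl](pyrrolidin-1-yl)methanone, via primary mesylate 14 (not isolated)
Conditions: MsCl, Et3N, CH2Cl2, −40 °C; then NaH, THF, 0 °C
Reagents that add atoms: none
Why: Selective mesylation of the primary alcohol followed by intramolecular Williamson etherification (5-exo-tet) by the benzylic alkoxide closes the THF ring with retention at the benzylic carbon, which turns the anti,trans stereotriad into the all-cis ring without acid.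

Step 11
Reactants: 15 [(2R,3S,4R)-2-(4-allyloxy-3-methoxyphenyl)-4-[3-methoxy-4-(triisopropylsilyloxy)benzyl]tetrahydrofuran-3-yl](pyrrolidin-1-yl)methanone
Product: 16 [(2R,3S,4R)-2-(4-hydroxy-3-methoxyphenyl)-4-[3-methoxy-4-(triisopropylsilyloxy)benzyl]tetrahydrofuran-3-yl](pyrrolidin-1-yl)methanone
Conditions: Pd(PPh3)4 (5 mol%), morpholine, THF, rt
Reagents that add atoms: none
Why: Tsuji–Trost deallylation with zerovalent palladium and morpholine as allyl acceptor frees the ring B phenol under neutral conditions that spare the aryl silyl ether, the amide and the labile benzylic ether of the THF ring.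

Step 12
Reactants: 16 [(2R,3S,4R)-2-(4-hydroxy-3-methoxyphenyl)-4-[3-methoxy-4-(triisopropylsilyloxy)benzyl]tetrahydrofuran-3-yl](pyrrolidin-1-yl)methanone
Product: 17 [(2R,3S,4R)-2-(4-hydroxy-3-iodo-5-methoxyphenyl)-4-[3-methoxy-4-(triisopropylsilyloxy)benzyl]tetrahydrofuran-3-yl](pyrrolidin-1-yl)methanone
Conditions: I2, morpholine, CH2Cl2, 0 °C
Reagents that add atoms: iodine, II
Why: Electrophilic iodination of the phenol in the presence of the amine should occur at the only free ortho position of ring B (para is blocked), the silylated ring A being far less reactive.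

Step 13
Reactants: 18 5-iodovanillin (4-hydroxy-3-iodo-5-methoxybenzaldehyde), 4 4-(bromomethyl)-2-methoxy-1-(triisopropylsilyloxy)benzene
Product: 19 3-iodo-5-methoxy-4-{[3-methoxy-4-(triisopropylsilyloxy)benzyl]oxy}benzaldehyde
Conditions: K2CO3, DMF, rt
Reagents that add atoms: none
Why: Williamson O-alkylation of the acidic phenol with the reactive benzylic bromide installs ring F and the methylene that becomes C2 of ring E.

Step 14
Reactants: 19 3-iodo-5-methoxy-4-{[3-methoxy-4-(triisopropylsilyloxy)benzyl]oxy}benzaldehyde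
Product: 20 ethyl 2-diazo-2-(5-formyl-3-methoxy-2-{[3-methoxy-4-(triisopropylsilyloxy)benzyl]oxy}phenyl)acetate
Conditions: ethyl diazoacetate, Pd(PPh3)4 (5 mol%), Ag2CO3 (0.5 equiv), Et3N, toluene, rt
Reagents that add atoms: ethyl diazoacetate, CCOC(=O)C=[N+]=[N-]
Why: Palladium-catalysed cross-coupling of the aryl iodide with the C–H bond of ethyl diazoacetate (silver carbonate as halide scavenger) should install the donor/acceptor diazo ester ortho to the benzyloxy group with the diazo function retained.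

Step 15
Reactants: 20 ethyl 2-diazo-2-(5-formyl-3-methoxy-2-{[3-methoxy-4-(triisopropylsilyloxy)benzyl]oxy}phenyl)acetate
Product: 21 ethyl (2S,3R)-5-formyl-7-methoxy-2-[3-methoxy-4-(triisopropylsilyloxy)phenyl]-2,3-dihydrobenzofuran-3-carboxylate (cis)
Conditions: Rh2(R-PTTL)4 (1 mol%), toluene, −40 °C, slow addition, high dilution
Reagents that add atoms: none
Why: Enantioselective intramolecular 1,5 C–H insertion of the dirhodium carbenoid into the ether-activated benzylic methylene closes ring E; the chiral dirhodium tetrakis(N-phthaloyl-tert-leucinate) selects the benzylic hydrogen (C2 = S) and the concerted insertion gives the cis ester (C3 = R), high dilution suppressing attack of the carbenoid on the aldehyde.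

Step 16
Reactants: 21 ethyl (2S,3R)-5-formyl-7-methoxy-2-[3-methoxy-4-(triisopropylsilyloxy)phenyl]-2,3-dihydrobenzofuran-3-carboxylate
Product: 22 ethyl (2S,3R)-5-(hydroxymethyl)-7-methoxy-2-[3-methoxy-4-(triisopropylsilyloxy)phenyl]-2,3-dihydrobenzofuran-3-carboxylate (cis)
Conditions: NaBH4, CeCl3·7H2O, EtOH/THF, −40 °C
Reagents that add atoms: none
Why: Luche reduction converts the aldehyde chemoselectively to the benzylic alcohol at low temperature, without reducing the ester and with little basicity to disturb the cis ester (any epimerisation would be harmless, since step 20 sets this centre).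

Step 17
Reactants: 17 [(2R,3S,4R)-2-(4-hydroxy-3-iodo-5-methoxyphenyl)-4-[3-methoxy-4-(triisopropylsilyloxy)benzyl]tetrahydrofuran-3-yl](pyrrolidin-1-yl)methanone, 22 ethyl (2S,3R)-5-(hydroxymethyl)-7-methoxy-2-[3-methoxy-4-(triisopropylsilyloxy)phenyl]-2,3-dihydrobenzofuran-3-carboxylate
Product: 23 ethyl (2S,3R)-5-{[2-iodo-6-methoxy-4-((2R,3S,4R)-4-[3-methoxy-4-(triisopropylsilyloxy)benzyl]-3-(pyrrolidine-1-carbonyl)tetrahydrofuran-2-yl)phenoxy]methyl}-7-methoxy-2-[3-methoxy-4-(triisopropylsilyloxy)phenyl]-2,3-dihydrobenzofuran-3-carboxylate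
Conditions: PPh3, DIAD, toluene, 0 °C to rt
Reagents that add atoms: none
Why: Mitsunobu etherification joins the acidic iodophenol of the western half to the primary benzylic alcohol of the eastern half under neutral conditions that leave all stereocentres untouched.

Step 18
Reactants: 23 the aryl iodide benzyl ether from step 17
Product: 24 ethyl (2S,3R)-5-{[2-(1-diazo-2-ethoxy-2-oxoethyl)-6-methoxy-4-((2R,3S,4R)-4-[3-methoxy-4-(triisopropylsilyloxy)benzyl]-3-(pyrrolidine-1-carbonyl)tetrahydrofuran-2-yl)phenoxy]methyl}-7-methoxy-2-[3-methoxy-4-(triisopropylsilyloxy)phenyl]-2,3-dihydrobenzofuran-3-carboxylate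
Conditions: ethyl diazoacetate, Pd(PPh3)4 (10 mol%), Ag2CO3 (0.5 equiv), Et3N, toluene, rt
Reagents that add atoms: ethyl diazoacetate, CCOC(=O)C=[N+]=[N-]
Why: The same palladium-catalysed coupling of an aryl iodide with ethyl diazoacetate as in step 14 places the donor/acceptor diazo ester on ring B next to the benzylic ether, under mild base that the esters, the amide and the silyl ethers tolerate.

Step 19
Reactants: 24 the ring B aryldiazoacetate from step 18
Product: 25 ethyl (2R,3S)-2-[(2S,3R)-3-(ethoxycarbonyl)-7-methoxy-2-(3-methoxy-4-(triisopropylsilyloxy)phenyl)-2,3-dihydrobenzofuran-5-yl]-7-methoxy-5-[(2R,3S,4R)-4-(3-methoxy-4-(triisopropylsilyloxy)benzyl)-3-(pyrrolidine-1-carbonyl)tetrahydrofuran-2-yl]-2,3-dihydrobenzofuran-3-carboxylate (rings C and E both cis)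
Conditions: Rh2(S-PTTL)4 (2 mol%), toluene, −40 to 0 °C, slow addition, high dilution
Reagents that add atoms: none
Why: Loss of N2 from the diazo ester at the chiral dirhodium tetrakis(N-phthaloyl-tert-leucinate) gives a donor/acceptor carbenoid on ring B, which inserts in a concerted, asynchronous hydride-transfer and C–C-forming event into one C–H bond of the adjacent O–CH2–aryl methylene; the closest known reaction type is the enantioselective intramolecular C–H insertion of ortho-benzyloxy aryldiazoacetates to cis-2-aryl-2,3-dihydrobenzofuran-3-carboxylates. Ring C is closed by the new C2–C3 bond through a five-centre 1,5-insertion transition state, the only ring-forming event of the step. C2 (R) is set by the catalyst, which chooses between the two diastereotopic benzylic hydrogens, and C3 is set cis to the C2 aryl group (S in the ester) by the geometry of the concerted insertion, to be turned into the required trans centre in step 20. The step needs site selectivity for this methylene over every other C–H bond, which is secured by the five-membered transition state and by activation from the ether oxygen and electron-rich ring D, the benzylic ether C–H bonds of the THF ring and of ring E being out of geometric reach. It also needs chemoselectivity against cycloaddition to ring D and ylide formation at the amide or ether oxygens, which the stabilised donor/acceptor carbenoid, low temperature and slow addition at high dilution should secure. The existing stereocentres of both halves lie far from the reacting centres, so catalyst control is expected to dominate.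

Step 20
Reactants: 25 the cis,cis diester from step 19
Product: 26 ethyl (2R,3R)-2-[(2S,3S)-3-(ethoxycarbonyl)-7-methoxy-2-(3-methoxy-4-(triisopropylsilyloxy)phenyl)-2,3-dihydrobenzofuran-5-yl]-7-methoxy-5-[(2R,3S,4R)-4-(3-methoxy-4-(triisopropylsilyloxy)benzyl)-3-(pyrrolidine-1-carbonyl)tetrahydrofuran-2-yl]-2,3-dihydrobenzofuran-3-carboxylate (rings C and E both trans)
Conditions: NaOEt (0.5 equiv), EtOH/THF, 0 °C to rt
Reagents that add atoms: none
Why: Ethoxide-catalysed epimerisation at the acidic benzylic C3–H of both aryl esters gives the thermodynamically favoured trans esters of rings C and E in one operation, while the much less acidic amide alpha-centre of the THF ring and both C2 centres are not touched.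

Step 21
Reactants: 26 the trans,trans diester from step 20
Product: 27 {(2R,3S)-2-[(2S,3R)-3-(hydroxymethyl)-7-methoxy-2-(3-methoxy-4-(triisopropylsilyloxy)phenyl)-2,3-dihydrobenzofuran-5-yl]-5-[(2R,3R,4R)-3-(hydroxymethyl)-4-(3-methoxy-4-(triisopropylsilyloxy)benzyl)tetrahydrofuran-2-yl]-7-methoxy-2,3-dihydrobenzofuran-3-yl}methanol
Conditions: LiH2NBH3 (from BH3·NH3 and LiN(iPr)2), THF, 0 °C to rt
Reagents that add atoms: none
Why: Lithium amidotrihydroborate reduces esters and hindered tertiary amides to primary alcohols, so both ethyl esters and the pyrrolidine amide should give the three CH2OH groups in one operation without epimerisation.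

Step 22
Reactants: 27 the bis(triisopropylsilyl) ether from step 21
Product: 28 CNP0395728.1, 4-{[(3R,4R,5R)-5-{(2R,3S)-2-[(2S,3R)-2-(4-hydroxy-3-methoxyphenyl)-3-(hydroxymethyl)-7-methoxy-2,3-dihydrobenzofuran-5-yl]-3-(hydroxymethyl)-7-methoxy-2,3-dihydrobenzofuran-5-yl}-4-(hydroxymethyl)tetrahydrofuran-3-yl]methyl}-2-methoxyphenol
Conditions: TBAF, AcOH, THF, 0 °C to rt
Reagents that add atoms: none
Why: Fluoride-induced cleavage of the two aryl silyl ethers, buffered with acetic acid, releases the phenols of rings A and F without acid that would epimerise the all-cis THF ring.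

Compound list
1 | vanillin (4-hydroxy-3-methoxybenzaldehyde) | COc1cc(C=O)ccc1O | starting material
2 | 3-methoxy-4-(triisopropylsilyloxy)benzaldehyde | COc1cc(C=O)ccc1O[Si](C(C)C)(C(C)C)C(C)C | intermediate
3 | [3-methoxy-4-(triisopropylsilyloxy)phenyl]methanol | COc1cc(CO)ccc1O[Si](C(C)C)(C(C)C)C(C)C | intermediate
4 | 4-(bromomethyl)-2-methoxy-1-(triisopropylsilyloxy)benzene | COc1cc(CBr)ccc1O[Si](C(C)C)(C(C)C)C(C)C | intermediate
5 | 4-bromofuran-2(5H)-one | BrC1=CC(=O)OC1 | starting material
6 | [3-methoxy-4-(triisopropylsilyloxy)benzyl]zinc bromide (not isolated) | COc1cc(C[Zn]Br)ccc1O[Si](C(C)C)(C(C)C)C(C)C | intermediate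
7 | 4-[3-methoxy-4-(triisopropylsilyloxy)benzyl]furan-2(5H)-one | COc1cc(CC2=CC(=O)OC2)ccc1O[Si](C(C)C)(C(C)C)C(C)C | intermediate
8 | (R)-4-[3-methoxy-4-(triisopropylsilyloxy)benzyl]dihydrofuran-2(3H)-one | COc1cc(C[C@H]2COC(=O)C2)ccc1O[Si](C(C)C)(C(C)C)C(C)C | intermediate
9 | 4-(allyloxy)-3-methoxybenzaldehyde | C=CCOc1ccc(C=O)cc1OC | starting material
10 | (3S,4R)-3-[(4-allyloxy-3-methoxyphenyl)(hydroxy)methyl]-4-[3-methoxy-4-(triisopropylsilyloxy)benzyl]dihydrofuran-2(3H)-one, both carbinol epimers | COc1cc(C[C@H]2COC(=O)[C@@H]2C(O)c2ccc(OCC=C)c(OC)c2)ccc1O[Si](C(C)C)(C(C)C)C(C)C | intermediate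
11 | (3S,4R)-3-(4-allyloxy-3-methoxybenzoyl)-4-[3-methoxy-4-(triisopropylsilyloxy)benzyl]dihydrofuran-2(3H)-one | COc1cc(C[C@H]2COC(=O)[C@@H]2C(=O)c2ccc(OCC=C)c(OC)c2)ccc1O[Si](C(C)C)(C(C)C)C(C)C | intermediate
12 | (3S,4R)-3-[(R)-(4-allyloxy-3-methoxyphenyl)(hydroxy)methyl]-4-[3-methoxy-4-(triisopropylsilyloxy)benzyl]dihydrofuran-2(3H)-one | COc1cc(C[C@H]2COC(=O)[C@@H]2[C@@H](O)c2ccc(OCC=C)c(OC)c2)ccc1O[Si](C(C)C)(C(C)C)C(C)C | intermediate
13 | (2S,3R)-2-[(R)-(4-allyloxy-3-methoxyphenyl)(hydroxy)methyl]-4-hydroxy-3-[3-methoxy-4-(triisopropylsilyloxy)benzyl]-1-(pyrrolidin-1-yl)butan-1-one | COc1cc(C[C@@H](CO)[C@H](C(=O)N2CCCC2)[C@@H](O)c2ccc(OCC=C)c(OC)c2)ccc1O[Si](C(C)C)(C(C)C)C(C)C | intermediate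
14 | primary methanesulfonate of 13 (not isolated) | COc1cc(C[C@@H](COS(C)(=O)=O)[C@H](C(=O)N2CCCC2)[C@@H](O)c2ccc(OCC=C)c(OC)c2)ccc1O[Si](C(C)C)(C(C)C)C(C)C | intermediate
15 | [(2R,3S,4R)-2-(4-allyloxy-3-methoxyphenyl)-4-[3-methoxy-4-(triisopropylsilyloxy)benzyl]tetrahydrofuran-3-yl](pyrrolidin-1-yl)methanone (all-cis) | COc1cc(C[C@H]2CO[C@@H](c3ccc(OCC=C)c(OC)c3)[C@H]2C(=O)N2CCCC2)ccc1O[Si](C(C)C)(C(C)C)C(C)C | intermediate
16 | [(2R,3S,4R)-2-(4-hydroxy-3-methoxyphenyl)-4-[3-methoxy-4-(triisopropylsilyloxy)benzyl]tetrahydrofuran-3-yl](pyrrolidin-1-yl)methanone | COc1cc(C[C@H]2CO[C@@H](c3ccc(O)c(OC)c3)[C@H]2C(=O)N2CCCC2)ccc1O[Si](C(C)C)(C(C)C)C(C)C | intermediate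
17 | [(2R,3S,4R)-2-(4-hydroxy-3-iodo-5-methoxyphenyl)-4-[3-methoxy-4-(triisopropylsilyloxy)benzyl]tetrahydrofuran-3-yl](pyrrolidin-1-yl)methanone | COc1cc(C[C@H]2CO[C@@H](c3cc(I)c(O)c(OC)c3)[C@H]2C(=O)N2CCCC2)ccc1O[Si](C(C)C)(C(C)C)C(C)C | intermediate
18 | 5-iodovanillin (4-hydroxy-3-iodo-5-methoxybenzaldehyde) | COc1cc(C=O)cc(I)c1O | starting material
19 | 3-iodo-5-methoxy-4-{[3-methoxy-4-(triisopropylsilyloxy)benzyl]oxy}benzaldehyde | COc1cc(C=O)cc(I)c1OCc1ccc(O[Si](C(C)C)(C(C)C)C(C)C)c(OC)c1 | intermediate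
20 | ethyl 2-diazo-2-(5-formyl-3-methoxy-2-{[3-methoxy-4-(triisopropylsilyloxy)benzyl]oxy}phenyl)acetate | CCOC(=O)C(=[N+]=[N-])c1cc(C=O)cc(OC)c1OCc1ccc(O[Si](C(C)C)(C(C)C)C(C)C)c(OC)c1 | intermediate
21 | ethyl (2S,3R)-5-formyl-7-methoxy-2-[3-methoxy-4-(triisopropylsilyloxy)phenyl]-2,3-dihydrobenzofuran-3-carboxylate (cis) | O=Cc1cc(OC)c2c(c1)[C@@H](C(=O)OCC)[C@@H](c1ccc(O[Si](C(C)C)(C(C)C)C(C)C)c(OC)c1)O2 | intermediate
22 | ethyl (2S,3R)-5-(hydroxymethyl)-7-methoxy-2-[3-methoxy-4-(triisopropylsilyloxy)phenyl]-2,3-dihydrobenzofuran-3-carboxylate (cis) | OCc1cc(OC)c2c(c1)[C@@H](C(=O)OCC)[C@@H](c1ccc(O[Si](C(C)C)(C(C)C)C(C)C)c(OC)c1)O2 | intermediate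
23 | aryl iodide benzyl ether: ring B of 17 O-alkylated by the ring D methylene of 22 (name in step 17) | COc1cc(C[C@H]2CO[C@@H](c3cc(I)c(OCc4cc(OC)c5c(c4)[C@@H](C(=O)OCC)[C@@H](c4ccc(O[Si](C(C)C)(C(C)C)C(C)C)c(OC)c4)O5)c(OC)c3)[C@H]2C(=O)N2CCCC2)ccc1O[Si](C(C)C)(C(C)C)C(C)C | intermediate
24 | ring B aryldiazoacetate: 23 with C(=N2)CO2Et in place of iodine (name in step 18) | COc1cc(C[C@H]2CO[C@@H](c3cc(C(=[N+]=[N-])C(=O)OCC)c(OCc4cc(OC)c5c(c4)[C@@H](C(=O)OCC)[C@@H](c4ccc(O[Si](C(C)C)(C(C)C)C(C)C)c(OC)c4)O5)c(OC)c3)[C@H]2C(=O)N2CCCC2)ccc1O[Si](C(C)C)(C(C)C)C(C)C | intermediate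
25 | diester with ring C cis (2R,3S) and ring E cis (2S,3R), THF ring (2R,3S,4R) amide (name in step 19) | COc1cc(C[C@H]2CO[C@@H](c3cc(OC)c4c(c3)[C@H](C(=O)OCC)[C@H](c3cc(OC)c5c(c3)[C@@H](C(=O)OCC)[C@@H](c3ccc(O[Si](C(C)C)(C(C)C)C(C)C)c(OC)c3)O5)O4)[C@H]2C(=O)N2CCCC2)ccc1O[Si](C(C)C)(C(C)C)C(C)C | intermediate
26 | diester with ring C trans (2R,3R) and ring E trans (2S,3S), THF ring (2R,3S,4R) amide (name in step 20) | COc1cc(C[C@H]2CO[C@@H](c3cc(OC)c4c(c3)[C@@H](C(=O)OCC)[C@H](c3cc(OC)c5c(c3)[C@H](C(=O)OCC)[C@@H](c3ccc(O[Si](C(C)C)(C(C)C)C(C)C)c(OC)c3)O5)O4)[C@H]2C(=O)N2CCCC2)ccc1O[Si](C(C)C)(C(C)C)C(C)C | intermediate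
27 | bis(triisopropylsilyl) ether of the target at the ring A and ring F phenols (name in step 21) | COc1cc(C[C@H]2CO[C@@H](c3cc(OC)c4c(c3)[C@@H](CO)[C@H](c3cc(OC)c5c(c3)[C@H](CO)[C@@H](c3ccc(O[Si](C(C)C)(C(C)C)C(C)C)c(OC)c3)O5)O4)[C@H]2CO)ccc1O[Si](C(C)C)(C(C)C)C(C)C | intermediate
28 | CNP0395728.1: THF ring (2R,3R,4R) all-cis, ring C (2R,3S) trans, ring E (2S,3R) trans (name in step 22) | COc1cc(C[C@H]2CO[C@@H](c3cc(OC)c4c(c3)[C@@H](CO)[C@H](c3cc(OC)c5c(c3)[C@H](CO)[C@@H](c3ccc(O)c(OC)c3)O5)O4)[C@H]2CO)ccc1O | target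

Total step count: 22. Longest linear sequence: 18 steps (steps 1 to 12, then 17 to 22); steps 13 to 16 build the eastern half from 18 and the shared bromide 4.

Steps most likely to fail

Step 19 (ring C closure). The catalyst may discriminate poorly between the two benzylic hydrogens in so large a substrate, giving both cis diastereomers. The carbenoid may also be diverted into cycloaddition with ring D, ylide formation at the amide oxygen or carbene dimerisation. The fallback sets out from 17 and 21 and comes back at 27. Wittig methylenation of 21 (Ph3P=CH2, THF, 0 °C) gives the styrene F1; the basic ylide is expected to turn ring E into its trans ester at the same time, which is wanted. Cross-metathesis with (Z)-but-2-ene-1,4-diol (second-generation Grubbs catalyst, CH2Cl2, 40 °C) gives the (E)-cinnamyl alcohol F2. Heck-type oxyarylation of F2 with iodophenol 17 (Pd(OAc)2, Ag2CO3, acetone, 60 °C) then forms ring C, still as the last ring: the aryl group adds to the alkene carbon remote from ring D and the phenol oxygen closes onto the benzylic carbon, giving the trans 2-aryl-3-hydroxymethyl ring. Without catalyst control both trans diastereomers are expected; they are separated by chromatography, and the 2R,3S isomer is the ring C alcohol F3. Reduction of F3 under the conditions of step 21 gives 27.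

Step 18 (diazo ester on the hindered iodide). Oxidative addition or transfer of the diazo partner may be slow at the electron-rich iodide flanked by the benzyloxy group, so that the diazo ester decomposes before it couples. The fallback sets out from 23 and comes back at 26. Palladium-catalysed alpha-arylation with the Reformatsky reagent (BrZnCH2CO2Et, Pd2(dba)3, XPhos, THF, 60 °C) gives the arylacetate F4. Regitz diazo transfer (4-acetamidobenzenesulfonyl azide, DBU, MeCN, 0 °C to rt) then gives the diazo ester F5; DBU is expected to epimerise the ring E ester to trans on the way, so F5 is the ring E epimer of 24. The C–H insertion of step 19 applied to F5 gives the insertion product F6 (ring C cis, ring E trans), and the conditions of step 20 take F6 to 26.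

Step 10 (closure of the all-cis THF ring). The amide oxygen may displace the mesylate faster than the hindered benzylic alkoxide (which leads back to lactone 12), the crowded all-cis closure may be slow, and the centre next to the amide may epimerise under base. The fallback sets out from 13 and comes back at 15. Chemoselective oxidation of the primary alcohol (TEMPO, PhI(OAc)2, CH2Cl2, rt) runs through the lactol to the gamma-lactone F7, in which the benzylic oxygen is already bonded to the former CH2OH carbon. Reduction with iBu2AlH (CH2Cl2, −78 °C) gives the lactol F8, and ionic hydrogenation (Et3SiH, BF3·OEt2, CH2Cl2, −78 °C) removes the anomeric hydroxyl to give 15. The ring C–O bond is made here by hemiacetal formation and not by displacement, and the carbon that is reduced ends as a CH2, so no stereocentre is at stake.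

Further compounds
F1 | step 19 | ethyl (2S,3S)-7-methoxy-2-[3-methoxy-4-(triisopropylsilyloxy)phenyl]-5-vinyl-2,3-dihydrobenzofuran-3-carboxylate (trans) | C=Cc1cc(OC)c2c(c1)[C@H](C(=O)OCC)[C@@H](c1ccc(O[Si](C(C)C)(C(C)C)C(C)C)c(OC)c1)O2
F2 | step 19 | ethyl (2S,3S)-5-[(E)-3-hydroxyprop-1-enyl]-7-methoxy-2-[3-methoxy-4-(triisopropylsilyloxy)phenyl]-2,3-dihydrobenzofuran-3-carboxylate (trans) | OC/C=C/c1cc(OC)c2c(c1)[C@H](C(=O)OCC)[C@@H](c1ccc(O[Si](C(C)C)(C(C)C)C(C)C)c(OC)c1)O2
F3 | step 19 | analogue of 26 with CH2OH in place of the ring C ester: ring C (2R,3S) trans alcohol, ring E (2S,3S) trans ethyl ester, THF ring amide | COc1cc(C[C@H]2CO[C@@H](c3cc(OC)c4c(c3)[C@@H](CO)[C@H](c3cc(OC)c5c(c3)[C@H](C(=O)OCC)[C@@H](c3ccc(O[Si](C(C)C)(C(C)C)C(C)C)c(OC)c3)O5)O4)[C@H]2C(=O)N2CCCC2)ccc1O[Si](C(C)C)(C(C)C)C(C)C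
F4 | step 18 | arylacetate: 23 with CH2CO2Et in place of iodine (ring E cis) | COc1cc(C[C@H]2CO[C@@H](c3cc(CC(=O)OCC)c(OCc4cc(OC)c5c(c4)[C@@H](C(=O)OCC)[C@@H](c4ccc(O[Si](C(C)C)(C(C)C)C(C)C)c(OC)c4)O5)c(OC)c3)[C@H]2C(=O)N2CCCC2)ccc1O[Si](C(C)C)(C(C)C)C(C)C
F5 | step 18 | ring E epimer of 24: aryldiazoacetate with ring E (2S,3S) trans ester | COc1cc(C[C@H]2CO[C@@H](c3cc(C(=[N+]=[N-])C(=O)OCC)c(OCc4cc(OC)c5c(c4)[C@H](C(=O)OCC)[C@@H](c4ccc(O[Si](C(C)C)(C(C)C)C(C)C)c(OC)c4)O5)c(OC)c3)[C@H]2C(=O)N2CCCC2)ccc1O[Si](C(C)C)(C(C)C)C(C)C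
F6 | step 18 | ring E epimer of 25: ring C (2R,3S) cis ester, ring E (2S,3S) trans ester | COc1cc(C[C@H]2CO[C@@H](c3cc(OC)c4c(c3)[C@H](C(=O)OCC)[C@H](c3cc(OC)c5c(c3)[C@H](C(=O)OCC)[C@@H](c3ccc(O[Si](C(C)C)(C(C)C)C(C)C)c(OC)c3)O5)O4)[C@H]2C(=O)N2CCCC2)ccc1O[Si](C(C)C)(C(C)C)C(C)C
F7 | step 10 | 5-oxo analogue of 15: gamma-lactone with the benzylic oxygen acylated by the former CH2OH carbon | COc1cc(C[C@H]2C(=O)O[C@@H](c3ccc(OCC=C)c(OC)c3)[C@H]2C(=O)N2CCCC2)ccc1O[Si](C(C)C)(C(C)C)C(C)C
F8 | step 10 | 5-hydroxy analogue of 15: lactol, both anomers | COc1cc(C[C@H]2C(O)O[C@@H](c3ccc(OCC=C)c(OC)c3)[C@H]2C(=O)N2CCCC2)ccc1O[Si](C(C)C)(C(C)C)C(C)C
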